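The numbers in the tables were generated by integration for substances that don't exist; scatter was added.

At early times the open dimer runs ahead of the ring in the south-east flask (26.9% against 9.1% at 0.200 min), but from 1.50 min on the dimer readings stay flat while the ring climbs, so I count whatever is still unread there as future ring.

common to all: activator 1.95 M

| run | substrate | remark | time |
|---|---|---|---|
| south-east | 1.5 M | the very flask that is asked about, followed so far |  |
| south | 3 M | run made earlier |  |
| flask | 1.5 M |  | 30 min |

| run | time / min | ring / % | open dimer / % | substrate / % |
|---|---|---|---|---|
| south-east | 0.200 | 9.1 | 26.9 | 25.6 |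
| south-east | 0.500 | 23.8 | 39.1 | 12.0 |
| south-east | 1.00 | 33.7 | 45.1 | 7.0 |
| south-east | 1.50 | 37.9 | 48.3 | 6.6 |
| south-east | 2.00 | 41.9 | 48.5 | 1.8 |
| south-east | 3.00 | 49.7 | 48.2 | 0.8 |
| south-east | 4.00 | 48.9 | 48.5 | 0.6 |
| south | 1.50 | 22.1 | 58.9 | 8.6 |
| south | 5.00 | 27.1 | 62.8 | 3.6 |
| south | 8.00 | 32.8 | 63.7 | 0.9 |
| south | 12.0 | 30.2 | 64.9 | 2.6 |
| south | 20.0 | 32.2 | 65.6 | 1.0 |
| south | 25.0 | 32.9 | 63.8 | 1.0 |
| south | 30.0 | 31.6 | 64.7 | 1.5 |

(readings scatter by 1 percentage point)

- percent here means substrate units held: one open dimer counts as two
- what was read earlier has a scatter of 1 percentage point, one standard deviation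
- the reaction counts as stopped when no species that holds the substrate changes by six tenths of a point or more over the second half of the time

- why nothing more happens at 30 min, or that something still does (the activator has run out first / forward and back rates have come level / it is still moving / all of the substrate has reacted)
- the ring standing at 30 min, as a percentage of the substrate charged
- the open dimer standing at 30 min, as a percentage of the substrate charged

I define a selectivity factor ρ: final dimer over final ring, divided by the substrate charge c, with ring taken as the charge minus the dimer. The south-east reading at 4.00 min gives ρ = 0.628 M⁻¹. If the ring closes by itself while the dimer needs a second substrate, the ratio of their rates is proportional to substrate, so I expect ρ to carry across substrate charges at a fixed activator charge. The south run, with the same activator charge, tests this: dimer fraction ρc/(1+ρc) gives 65.3%, and its reading at 30.0 min is 64.7%.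

Taking one activator per ring and one per dimer, this flask needs 1.14 M of 1.95 M, so substrate is the limiting reagent. I expect dimer 48.5% and ring 51.5%.

The forecast says all of the substrate has reacted, with ring 50% and dimer 48.4%, and holds that “neither product shows interconversion”. Its ring lies 1.5 percentage points below mine.

At 30 min the flask gives all of the substrate has reacted: ring 51.8%, dimer 48.2%.

    substrate + activated form → open dimer (k = 0.134 M⁻¹ s⁻¹)
    substrate ⇌ dormant form (K = 1.03, k = 0.0582 s⁻¹)
    substrate + activator → activated form (k = 0.0335 M⁻¹ s⁻¹)
    activated form → ring (k = 0.0718 s⁻¹)

In this flask at 30 min substrate stands at 0%, with 42% of the activator still there. Here ρc is 0.942, and the computed dimer over ring is 0.931.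

With 0.90 M of substrate, ρ gives dimer 36.1% and ring 63.9%. That flask computes to dimer 36.0% and ring 64.0%.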